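**Retrosynthetic overview**

1. The last disconnections remove the C9 acetate and the C8 (E)-2-(acetoxymethyl)but-2-enoate from an 8,9-diol that is stored as a cis-acetonide; the acid is made from tert-butyl acrylate and acetaldehyde.
2. Cutting C6–C7 (and the O–C12 acyl bond) opens the ten-membered carbocycle C1–C10 and the α-methylene-γ-butyrolactone together. Forward, a C6 enal and a C7-derived (Z)-2-(bromomethyl)enoate are joined by intramolecular CrCl2 Barbier allylation with lactonisation; this is the second ring-forming event.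
3. The strategy rests on the 3(2H)-furanone ring O–C3=C2–C1(=O)–C10, whose quaternary C10 carries methyl C14, the ring oxygen, the C1 ketone and C9. Cutting O–C3 and returning C14 from C10 to C1 gives an acyclic 2-hydroxy-2-alkynyl ketone (C10 ketone, C1 tertiary carbinol, C2≡C3). Forward, PtCl2 closes this ring first and moves the C1 configuration to C10.
4. The precursor is cut at C1–C2: an enyne Grignard reagent (C2–C6 and C15, from (Z)-3-methylpent-2-en-4-yn-1-ol) adds under chelation control to a methyl ketone cut out of L-rhamnose. The sugar supplies C7–C10, C1 and C14 with C8 and C9 already set; its C4 carbinol (C10) serves as a relay stereocentre and is oxidised afterwards.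

Key step: step 12

Remark: germacrane numbering is used throughout (C1 ketone, C2=C3, C4(C15)=C5, C6 lactone carbinol, C7, C8 ester carbinol, C9 acetate carbinol, quaternary C10 with methyl C14, C11–C13 the methylene lactone carbons); rhamnose C1–C6 become C7, C8, C9, C10, C1 and C14.
Remark: (Z)-3-methylpent-2-en-4-yn-1-ol is taken to be purchased as the single Z isomer.

**Route**

Step 1
Reactants: 1 L-rhamnose (α-L-rhamnopyranose, sold as the monohydrate)
Product: 2 allyl α-L-rhamnopyranoside
Conditions: allyl alcohol (solvent), AcCl (cat.), 70 °C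
Reagents that add atoms: allyl alcohol, C=CCO
Why: Fischer glycosidation under thermodynamic control gives the pyranoside with the axial (α) allyloxy group favoured by the anomeric effect and masks the future C7 in a form that can later be freed without strong acid.

Step 2
Reactants: 2 allyl α-L-rhamnopyranoside
Product: 3 allyl 2,3-O-isopropylidene-α-L-rhamnopyranoside
Conditions: 2,2-dimethoxypropane, TsOH·H2O (cat.), acetone, rt
Reagents that add atoms: 2,2-dimethoxypropane, COC(C)(C)OC
Why: Acid-catalysed acetal exchange engages the only cis-vicinal diol (O2/O3, the future C8 and C9 oxygens) as the five-membered isopropylidene acetal and leaves O4 (the future C10 oxygen) free.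

Step 3
Reactants: 3 allyl 2,3-O-isopropylidene-α-L-rhamnopyranoside
Product: 4 allyl 2,3-O-isopropylidene-4-O-(4-methoxybenzyl)-α-L-rhamnopyranoside
Conditions: NaH, 4-methoxybenzyl chloride, Bu4NI (cat.), DMF, 0 °C to rt
Reagents that add atoms: 4-methoxybenzyl chloride, COc1ccc(CCl)cc1
Why: Williamson etherification of the single free hydroxyl places on the future C10 oxygen a PMB ether that can chelate magnesium in step 9 and is removed oxidatively in step 10.

Step 4
Reactants: 4 allyl 2,3-O-isopropylidene-4-O-(4-methoxybenzyl)-α-L-rhamnopyranoside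
Product: 6 2,3-O-isopropylidene-4-O-(4-methoxybenzyl)-L-rhamnopyranose (α/β lactol), via prop-1-enyl glycoside 5 (not isolated)
Conditions: [Ir(cod)(PMePh2)2]PF6 (cat., activated with H2), THF, rt; then I2, NaHCO3, THF/H2O, rt
Reagents that add atoms: water, O
Why: Iridium-catalysed allyl-to-prop-1-enyl isomerisation followed by iodine-promoted hydrolysis of the enol ether frees the anomeric hydroxyl under near-neutral conditions that leave the acetonide and the PMB ether intact.

Step 5
Reactants: 6 2,3-O-isopropylidene-4-O-(4-methoxybenzyl)-L-rhamnopyranose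
Product: 7 2,3-O-isopropylidene-4-O-(4-methoxybenzyl)-L-rhamnitol (free hydroxyls at C7 and C1)
Conditions: NaBH4, MeOH, 0 °C to rt
Reagents that add atoms: none
Why: Borohydride reduction of the open-chain aldehyde in equilibrium with the lactol gives the acyclic alditol, which turns C7 into a primary alcohol and frees the C1 (rhamnose C5) hydroxyl.

Step 6
Reactants: 7 2,3-O-isopropylidene-4-O-(4-methoxybenzyl)-L-rhamnitol
Product: 8 1-O-TBS-2,3-O-isopropylidene-4-O-(4-methoxybenzyl)-L-rhamnitol (C7 OTBS, C1 OH)
Conditions: TBSCl, imidazole, CH2Cl2, 0 °C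
Reagents that add atoms: tert-butyldimethylsilyl chloride, CC(C)(C)[Si](C)(C)Cl
Why: Silylation with the bulky chlorosilane at 0 °C is selective for the primary C7 hydroxyl over the secondary C1 hydroxyl.

Step 7
Reactants: 8 1-O-TBS-2,3-O-isopropylidene-4-O-(4-methoxybenzyl)-L-rhamnitol
Product: 9 methyl ketone (C1 ketone with methyl C14, C10 OPMB, C8/C9 cis-acetonide, C7 OTBS)
Conditions: Dess–Martin periodinane, NaHCO3, CH2Cl2, 0 °C to rt
Reagents that add atoms: none
Why: Dess–Martin oxidation of the remaining secondary alcohol gives the methyl ketone under buffered, non-basic conditions that do not epimerise the neighbouring C10 ether carbon.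

Step 8
Reactants: 10 (Z)-3-methylpent-2-en-4-yn-1-ol
Product: 11 tert-butyl{[(Z)-3-methylpent-2-en-4-yn-1-yl]oxy}diphenylsilane
Conditions: TBDPSCl, imidazole, DMF, rt
Reagents that add atoms: tert-butyldiphenylsilyl chloride, CC(C)(C)[Si](Cl)(c1ccccc1)c1ccccc1
Why: Standard silylation of the primary allylic alcohol gives a robust TBDPS ether on the future C6 oxygen that survives the later selective removal of the C7 TBS group.

Step 9
Reactants: 9 methyl ketone; 11 TBDPS-protected (Z)-enyne
Product: 13 (1R)-tertiary propargylic alcohol (C1 bearing methyl, OH and the C2≡C3 enyne; C10 OPMB; C8/C9 acetonide; C7 OTBS; C6 OTBDPS; 4Z), via alkynylmagnesium bromide 12 (not isolated)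
Conditions: 11, EtMgBr, THF, 0 to 40 °C; then 9, Et2O/CH2Cl2, −78 to −20 °C; then aq. NH4Cl
Reagents that add atoms: none
Why: Chelation-controlled Grignard 1,2-addition to an α-alkoxy ketone, in which magnesium bridges the C1 carbonyl and the C10 PMB-ether oxygen and the alkynyl group enters the five-membered chelate from the face opposite to C9, which should set C1 as R.

Step 10
Reactants: 13 (1R)-tertiary propargylic alcohol
Product: 14 C1,C10-diol (secondary C10 OH, tertiary C1 OH)
Conditions: DDQ, CH2Cl2/pH 7 buffer, 0 °C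
Reagents that add atoms: none
Why: Oxidative cleavage of the PMB ether by DDQ in wet dichloromethane frees the C10 hydroxyl without touching the silyl ethers, the acetonide or the enyne.

Step 11
Reactants: 14 C1,C10-diol
Product: 15 (1R,8S,9S)-2-hydroxy-2-alkynyl ketone (C10 ketone, C1 carbinol with methyl and C2≡C3 enyne, C8/C9 acetonide, C7 OTBS, C6 OTBDPS)
Conditions: Dess–Martin periodinane, NaHCO3, CH2Cl2, 0 °C to rt
Reagents that add atoms: none
Why: Dess–Martin oxidation converts the secondary C10 alcohol into the ketone while the tertiary C1 alcohol cannot be oxidised, and the buffered medium avoids epimerisation at C9.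

Step 12
Reactants: 15 (1R,8S,9S)-2-hydroxy-2-alkynyl ketone
Product: 16 (8S,9S,10R)-3(2H)-furanone (ring O–C3=C2–C1(=O)–C10; C10 bearing methyl and C9; C3 bearing the (Z)-C4(C15)=C5–C6H2OTBDPS chain; C8/C9 acetonide; C7 OTBS)
Conditions: PtCl2 (10 mol %), toluene, 80 °C
Reagents that add atoms: none
Why: PtCl2 (divalent platinum) coordinates the C2≡C3 alkyne and the C10 ketone oxygen adds to C3, giving a cyclic oxocarbenium ion at C10 with a vinyl–platinum bond at C2; the methyl group on the neighbouring C1 carbinol then shifts to C10 while C1 becomes the ketone, and protodemetalation at C2 releases the furanone. The closest known reaction type is the PtCl2- or AuCl3-catalysed heterocyclisation with 1,2-alkyl shift of 2-hydroxy-2-alkynyl ketones to 3(2H)-furanones. The furanone ring (O, C3, C2, C1, C10) is the only ring closed, by 5-endo-dig O–C3 bond formation. The new C10 stereocentre is controlled by C1: the shift is suprafacial, so the methyl arrives on the ring face it occupied on C1 and (1R) in 15 should become (10R) in 16, which is a mechanistic expectation for a migrating methyl and not an established result. The step needs attack of the ketone oxygen at C3 instead of ionisation of the tertiary propargylic alcohol, and migration of methyl alone: the acyl group on C1 disfavours a C1 cation, the alkenyl group on C3 stabilises positive charge there, and methyl is the only substituent on C1 that can move. The Z geometry of C4=C5, the silyl ethers and the acetonide are spectators under these neutral conditions.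

Step 13
Reactants: 16 (8S,9S,10R)-3(2H)-furanone
Product: 17 C7 primary alcohol (C6 OTBDPS retained)
Conditions: HF·pyridine, pyridine, THF, 0 °C
Reagents that add atoms: none
Why: Buffered HF·pyridine cleaves the primary alkyl TBS ether much faster than the bulkier TBDPS ether, so only the C7 hydroxyl is freed.

Step 14
Reactants: 17 C7 primary alcohol
Product: 18 C7 aldehyde
Conditions: Dess–Martin periodinane, NaHCO3, CH2Cl2, 0 °C
Reagents that add atoms: none
Why: Dess–Martin oxidation gives the α-alkoxy aldehyde without base, so the C8 stereocentre next to the new carbonyl is not epimerised.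

Step 15
Reactants: 18 C7 aldehyde; 19 methyl acrylate
Product: 20 Morita–Baylis–Hillman adduct (methyl 2-methylene-3-hydroxy ester at C7, both C7 carbinol epimers)
Conditions: DABCO, methyl acrylate (excess), MeOH (trace), rt
Reagents that add atoms: none
Why: Morita–Baylis–Hillman reaction, in which DABCO adds to the acrylate and the resulting enolate adds to the activated α-alkoxy aldehyde to form the C7–C11 bond, the C7 carbinol configuration being irrelevant because C7 becomes sp2 in step 16.

Step 16
Reactants: 20 Morita–Baylis–Hillman adduct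
Product: 21 (Z)-2-(bromomethyl)enoate (C7=C11 double bond, C13 bromide, methyl ester, C6 OTBDPS)
Conditions: NBS, Me2S, CH2Cl2, 0 °C; then 20, −20 °C to rt
Reagents that add atoms: N-bromosuccinimide, O=C1CCC(=O)N1Br
Why: Corey–Kim-type activation of the allylic alcohol and SN2' attack of bromide at C13 give, with allylic transposition, the thermodynamically preferred (Z)-2-(bromomethyl)enoate.

Step 17
Reactants: 21 (Z)-2-(bromomethyl)enoate
Product: 22 C6 allylic alcohol
Conditions: HF·pyridine, THF, 0 °C to rt
Reagents that add atoms: none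
Why: HF·pyridine removes the TBDPS group from the primary allylic C6 oxygen without the basic fluoride that the allylic bromide would not tolerate.

Step 18
Reactants: 22 C6 allylic alcohol
Product: 23 (4Z)-C6 enal carrying the (Z)-2-(bromomethyl)enoate
Conditions: Dess–Martin periodinane, NaHCO3, CH2Cl2, 0 °C
Reagents that add atoms: none
Why: Buffered Dess–Martin oxidation of the Z-allylic alcohol gives the Z-enal without acid or base that could isomerise the C4=C5 double bond.

Step 19
Reactants: 23 (4Z)-C6 enal carrying the (Z)-2-(bromomethyl)enoate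
Product: 25 lactone acetonide (ten-membered carbocycle with trans-fused α-methylene-γ-butyrolactone, 6R,7S as in the target, 8,9-O-isopropylidene), via ring-closed hydroxy ester 24 (not isolated)
Conditions: CrCl2 (excess), THF, rt, slow addition at high dilution; then H2O
Reagents that add atoms: none
Why: Intramolecular Barbier (Nozaki–Hiyama-type) allylation, in which CrCl2 turns the allylic bromide into an allylchromium species that attacks the C6 aldehyde through its γ-carbon C7, closing the carbocycle and regenerating the C11=C13 methylene before the chromium alkoxide lactonises onto the methyl ester; open-chain 2-(bromomethyl)enoates tend to add syn, so the trans-fused (6R,7S) outcome relies on the folding imposed by the Z-alkene, the furanone bridge and the C8 acetal carbon.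

Step 20
Reactants: 25 lactone acetonide
Product: 26 8,9-diol
Conditions: AcOH/H2O (4:1), 45 °C
Reagents that add atoms: none
Why: Mild acid-catalysed hydrolysis of the isopropylidene acetal frees the C8/C9 cis-diol and leaves the lactone, the furanone and the alkenes untouched.

Step 21
Reactants: 27 tert-butyl acrylate; 28 acetaldehyde
Product: 29 tert-butyl 3-hydroxy-2-methylenebutanoate (racemic)
Conditions: DABCO, neat, rt
Reagents that add atoms: none
Why: Morita–Baylis–Hillman reaction builds the branched four-carbon acid skeleton, and the racemic carbinol disappears in step 22.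

Step 22
Reactants: 29 tert-butyl 3-hydroxy-2-methylenebutanoate
Product: 30 tert-butyl (Z)-2-(bromomethyl)but-2-enoate
Conditions: NBS, Me2S, CH2Cl2, 0 °C to rt
Reagents that add atoms: N-bromosuccinimide, O=C1CCC(=O)N1Br
Why: Corey–Kim-type bromination with SN2' transposition gives the thermodynamically favoured isomer with the methyl group trans to the ester, which fixes the double-bond geometry of the side chain.

Step 23
Reactants: 30 tert-butyl (Z)-2-(bromomethyl)but-2-enoate
Product: 31 tert-butyl (E)-2-(acetoxymethyl)but-2-enoate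
Conditions: KOAc, DMF, rt
Reagents that add atoms: potassium acetate, CC(=O)[O-].[K+]
Why: SN2 displacement of the primary allylic bromide by acetate keeps the double-bond geometry, the descriptor changing from Z to E only through the change of priorities.

Step 24
Reactants: 31 tert-butyl (E)-2-(acetoxymethyl)but-2-enoate
Product: 32 (E)-2-(acetoxymethyl)but-2-enoic acid
Conditions: TFA, CH2Cl2, 0 °C to rt
Reagents that add atoms: none
Why: Acidolysis of the tert-butyl ester with loss of isobutene frees the carboxylic acid without cleaving the primary acetate.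

Step 25
Reactants: 26 8,9-diol; 32 (E)-2-(acetoxymethyl)but-2-enoic acid
Product: 34 C8 mono-ester (C9 hydroxyl free), via mixed anhydride 33 (not isolated)
Conditions: 32, 2,4,6-trichlorobenzoyl chloride, Et3N, toluene, rt; then 26, DMAP, 0 °C
Reagents that add atoms: none
Why: Yamaguchi esterification, in which the mixed anhydride should acylate under DMAP catalysis the C8 hydroxyl in preference to the C9 hydroxyl that is flanked by the fully substituted C10, the E acid being the stable geometric isomer.

Step 26
Reactants: 34 C8 mono-ester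
Product: 35 CNP0325609.1 (target; 6R,7S,8S,9S,10R)
Conditions: Ac2O, DMAP, pyridine, CH2Cl2, rt
Reagents that add atoms: acetic anhydride, CC(=O)OC(C)=O
Why: DMAP-catalysed acetylation of the remaining hindered C9 secondary hydroxyl completes the target.

**Compound list**

1 | L-rhamnose (α-L-rhamnopyranose, sold as the monohydrate) | C[C@@H]1O[C@@H](O)[C@H](O)[C@H](O)[C@H]1O | starting material
2 | allyl α-L-rhamnopyranoside | C[C@@H]1O[C@@H](OCC=C)[C@H](O)[C@H](O)[C@H]1O | intermediate
3 | allyl 2,3-O-isopropylidene-α-L-rhamnopyranoside | C[C@@H]1O[C@@H](OCC=C)[C@@H]2OC(C)(C)O[C@@H]2[C@H]1O | intermediate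
4 | allyl 2,3-O-isopropylidene-4-O-(4-methoxybenzyl)-α-L-rhamnopyranoside | C[C@@H]1O[C@@H](OCC=C)[C@@H]2OC(C)(C)O[C@@H]2[C@H]1OCc3ccc(OC)cc3 | intermediate
5 | prop-1-enyl 2,3-O-isopropylidene-4-O-(4-methoxybenzyl)-α-L-rhamnopyranoside | C[C@@H]1O[C@@H](OC=CC)[C@@H]2OC(C)(C)O[C@@H]2[C@H]1OCc3ccc(OC)cc3 | intermediate
6 | 2,3-O-isopropylidene-4-O-(4-methoxybenzyl)-L-rhamnopyranose (α/β lactol) | C[C@@H]1OC(O)[C@@H]2OC(C)(C)O[C@@H]2[C@H]1OCc3ccc(OC)cc3 | intermediate
7 | 2,3-O-isopropylidene-4-O-(4-methoxybenzyl)-L-rhamnitol | OC[C@@H]1OC(C)(C)O[C@@H]1[C@@H](OCc2ccc(OC)cc2)[C@H](C)O | intermediate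
8 | 1-O-TBS-2,3-O-isopropylidene-4-O-(4-methoxybenzyl)-L-rhamnitol | CC(C)(C)[Si](C)(C)OC[C@@H]1OC(C)(C)O[C@@H]1[C@@H](OCc2ccc(OC)cc2)[C@H](C)O | intermediate
9 | methyl ketone (C1 ketone, C10 OPMB, C8/C9 cis-acetonide, C7 OTBS) | CC(C)(C)[Si](C)(C)OC[C@@H]1OC(C)(C)O[C@@H]1[C@@H](OCc2ccc(OC)cc2)C(C)=O | intermediate
10 | (Z)-3-methylpent-2-en-4-yn-1-ol | C#C/C(C)=C\CO | starting material
11 | tert-butyl{[(Z)-3-methylpent-2-en-4-yn-1-yl]oxy}diphenylsilane | C#C/C(C)=C\CO[Si](c1ccccc1)(c2ccccc2)C(C)(C)C | intermediate
12 | bromomagnesium acetylide of 11 | Br[Mg]C#C/C(C)=C\CO[Si](c1ccccc1)(c2ccccc2)C(C)(C)C | intermediate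
13 | (1R)-tertiary propargylic alcohol with C10 OPMB | CC(C)(C)[Si](C)(C)OC[C@@H]1OC(C)(C)O[C@@H]1[C@@H](OCc2ccc(OC)cc2)[C@](C)(O)C#C/C(C)=C\CO[Si](c3ccccc3)(c4ccccc4)C(C)(C)C | intermediate
14 | C1,C10-diol | CC(C)(C)[Si](C)(C)OC[C@@H]1OC(C)(C)O[C@@H]1[C@@H](O)[C@](C)(O)C#C/C(C)=C\CO[Si](c2ccccc2)(c3ccccc3)C(C)(C)C | intermediate
15 | (1R,8S,9S)-2-hydroxy-2-alkynyl ketone (key-step precursor) | CC(C)(C)[Si](C)(C)OC[C@@H]1OC(C)(C)O[C@@H]1C(=O)[C@](C)(O)C#C/C(C)=C\CO[Si](c2ccccc2)(c3ccccc3)C(C)(C)C | intermediate
16 | (8S,9S,10R)-3(2H)-furanone (key-step product) | CC(C)(C)[Si](c1ccccc1)(c2ccccc2)OC/C=C(/C)C3=CC(=O)[C@](C)(O3)[C@H]4OC(C)(C)O[C@H]4CO[Si](C)(C)C(C)(C)C | intermediate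
17 | C7 primary alcohol | CC(C)(C)[Si](c1ccccc1)(c2ccccc2)OC/C=C(/C)C3=CC(=O)[C@](C)(O3)[C@H]4OC(C)(C)O[C@H]4CO | intermediate
18 | C7 aldehyde | CC(C)(C)[Si](c1ccccc1)(c2ccccc2)OC/C=C(/C)C3=CC(=O)[C@](C)(O3)[C@H]4OC(C)(C)O[C@H]4C=O | intermediate
19 | methyl acrylate | C=CC(=O)OC | starting material
20 | Morita–Baylis–Hillman adduct (C7 epimers) | CC(C)(C)[Si](c1ccccc1)(c2ccccc2)OC/C=C(/C)C3=CC(=O)[C@](C)(O3)[C@H]4OC(C)(C)O[C@H]4C(O)C(=C)C(=O)OC | intermediate
21 | (Z)-2-(bromomethyl)enoate with C6 OTBDPS | CC(C)(C)[Si](c1ccccc1)(c2ccccc2)OC/C=C(/C)C3=CC(=O)[C@](C)(O3)[C@H]4OC(C)(C)O[C@H]4/C=C(/C(=O)OC)CBr | intermediate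
22 | C6 allylic alcohol | OC/C=C(/C)C1=CC(=O)[C@](C)(O1)[C@H]2OC(C)(C)O[C@H]2/C=C(/C(=O)OC)CBr | intermediate
23 | (4Z)-C6 enal with (Z)-2-(bromomethyl)enoate | O=C/C=C(/C)C1=CC(=O)[C@](C)(O1)[C@H]2OC(C)(C)O[C@H]2/C=C(/C(=O)OC)CBr | intermediate
24 | ring-closed C6 hydroxy ester (chromium alkoxide before work-up) | COC(=O)C(=C)[C@H]1[C@H](O)/C=C(/C)C2=CC(=O)[C@](C)(O2)[C@H]3OC(C)(C)O[C@@H]13 | intermediate
25 | lactone acetonide (6R,7S trans-fused α-methylene lactone, 8,9-O-isopropylidene) | C=C1C(=O)O[C@@H]2/C=C(/C)C3=CC(=O)[C@](C)(O3)[C@H]4OC(C)(C)O[C@H]4[C@@H]12 | intermediate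
26 | 8,9-diol | C=C1C(=O)O[C@@H]2/C=C(/C)C3=CC(=O)[C@](C)(O3)[C@@H](O)[C@@H](O)[C@@H]12 | intermediate
27 | tert-butyl acrylate | C=CC(=O)OC(C)(C)C | starting material
28 | acetaldehyde | CC=O | starting material
29 | tert-butyl 3-hydroxy-2-methylenebutanoate (racemic) | CC(O)C(=C)C(=O)OC(C)(C)C | intermediate
30 | tert-butyl (Z)-2-(bromomethyl)but-2-enoate | C/C=C(/C(=O)OC(C)(C)C)CBr | intermediate
31 | tert-butyl (E)-2-(acetoxymethyl)but-2-enoate | C/C=C(/C(=O)OC(C)(C)C)COC(C)=O | intermediate
32 | (E)-2-(acetoxymethyl)but-2-enoic acid | C/C=C(/C(=O)O)COC(C)=O | intermediate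
33 | mixed anhydride of 32 with 2,4,6-trichlorobenzoic acid | C/C=C(/C(=O)OC(=O)c1c(Cl)cc(Cl)cc1Cl)COC(C)=O | intermediate
34 | C8 mono-ester with free C9 hydroxyl | C=C1C(=O)O[C@@H]2/C=C(/C)C3=CC(=O)[C@](C)(O3)[C@@H](O)[C@@H](OC(=O)/C(=C/C)COC(C)=O)[C@@H]12 | intermediate
35 | CNP0325609.1 | C=C1C(=O)O[C@@H]2/C=C(/C)C3=CC(=O)[C@](C)(O3)[C@@H](OC(C)=O)[C@@H](OC(=O)/C(=C/C)COC(C)=O)[C@@H]12 | target

**Step count**

Total: 26 steps. Longest linear sequence: 21 steps (steps 1–7, 9–20, 25 and 26).

**Steps most likely to fail**

Step 12. The methyl group may fail to migrate to an oxocarbenium carbon that carries the electron-withdrawing acetal oxygen, so that ionisation of the propargylic alcohol or degradation of the enyne takes over, and the transfer of configuration may be incomplete. The fallback sets out from 8 and returns at 16; it builds the furanone without any shift, by conjugate cyclisation of a 4-hydroxy ynone whose C10 carbinol is made by chelation-controlled Grignard addition. DDQ removes the PMB group of 8 to give the 4,5-diol F1. NaIO4 cleaves the C10–C1 bond of F1 to the protected L-erythrose aldehyde F2. MeMgBr gives the C10 carbinol F3, and Dess–Martin oxidation gives the C10 methyl ketone F4. CH2=CHMgBr adds under chelation by the C9 acetal oxygen, from the face opposite to C8, to give the tertiary allylic alcohol F5 with the (10S) arrangement of methyl, oxygen and C9. Ozonolysis (O3, then PPh3) gives the 2-hydroxy aldehyde F6. The Grignard reagent 12 adds to give the propargylic diol F7, and Dess–Martin oxidation gives the 4-hydroxy ynone F8. Et2NH in ethanol closes F8 by 5-endo-dig oxa-Michael addition to furanone 16.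

Step 19. Ring closure may lose to intermolecular coupling and to simple reduction of the bromide, and the addition may follow the syn course usual for open-chain 2-(bromomethyl)enoates, giving the cis-fused lactone. The fallback sets out from 23 and returns at 25; C6 is then set by an SN2 inversion instead of by the allylation transition state, which presupposes that C7 has formed with the natural configuration. The cyclisation product with the wrong C6 configuration, the cis-fused C6-epimeric lactone F9, is opened with LiOH in THF/H2O to the seco hydroxy acid F10. Mitsunobu lactonisation (PPh3, diisopropyl azodicarboxylate, toluene) closes the lactone again with inversion at C6 and gives 25.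

Step 15. The hindered α-alkoxy aldehyde may react only slowly, so that base-mediated epimerisation at C8 and reversible amine addition to the dienone, with loss of the C4=C5 geometry, compete. The fallback sets out from 18 and returns at 20. The acrylate unit is added as a preformed vinylaluminium reagent, made by hydroalumination of methyl propiolate with iBu2AlH/HMPA in THF at 0 °C, which adds to the aldehyde at −78 °C without amine catalysis. This detour makes no compound outside the list.

Further compounds
F1 | step 12 | 1-O-TBS-2,3-O-isopropylidene-L-rhamnitol (4,5-diol) | CC(C)(C)[Si](C)(C)OC[C@@H]1OC(C)(C)O[C@@H]1[C@@H](O)[C@H](C)O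
F2 | step 12 | 4-O-TBS-2,3-O-isopropylidene-L-erythrose (C10 aldehyde) | CC(C)(C)[Si](C)(C)OC[C@@H]1OC(C)(C)O[C@@H]1C=O
F3 | step 12 | C10 secondary carbinol (epimer mixture) | CC(C)(C)[Si](C)(C)OC[C@@H]1OC(C)(C)O[C@@H]1C(C)O
F4 | step 12 | C10 methyl ketone | CC(C)(C)[Si](C)(C)OC[C@@H]1OC(C)(C)O[C@@H]1C(C)=O
F5 | step 12 | (10S)-tertiary allylic alcohol | CC(C)(C)[Si](C)(C)OC[C@@H]1OC(C)(C)O[C@@H]1[C@@](C)(O)C=C
F6 | step 12 | 2-hydroxy aldehyde (C1 aldehyde, C10 carbinol) | CC(C)(C)[Si](C)(C)OC[C@@H]1OC(C)(C)O[C@@H]1[C@@](C)(O)C=O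
F7 | step 12 | propargylic diol (C1 epimers) | CC(C)(C)[Si](C)(C)OC[C@@H]1OC(C)(C)O[C@@H]1[C@@](C)(O)C(O)C#C/C(C)=C\CO[Si](c2ccccc2)(c3ccccc3)C(C)(C)C
F8 | step 12 | 4-hydroxy ynone (C1 ketone, C10 tertiary carbinol) | CC(C)(C)[Si](C)(C)OC[C@@H]1OC(C)(C)O[C@@H]1[C@@](C)(O)C(=O)C#C/C(C)=C\CO[Si](c2ccccc2)(c3ccccc3)C(C)(C)C
F9 | step 19 | cis-fused C6-epimeric lactone acetonide | C=C1C(=O)O[C@H]2/C=C(/C)C3=CC(=O)[C@](C)(O3)[C@H]4OC(C)(C)O[C@H]4[C@@H]12
F10 | step 19 | seco hydroxy acid (C6 epimer) | OC(=O)C(=C)[C@H]1[C@@H](O)/C=C(/C)C2=CC(=O)[C@](C)(O2)[C@H]3OC(C)(C)O[C@@H]13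
F0 | step 15 | none | none
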